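The data are simulated for an exercise; noise was put on by code.

Gamma and epsilon were the two runs I had; ochre and grey were to follow with more free base.

in all of them: electrophile 20 mM (fed, over 15 min)

| run | nucleophile | free base | remark | time |
|---|---|---|---|---|
| gamma | 1 equiv | 0.58 equiv | run made earlier |  |
| epsilon | 1 equiv | 0.71 equiv | run made earlier |  |
| ochre | 1.00 equiv | 0.800 equiv |  | 30 min |
| grey | 1.00 equiv | 1.00 equiv |  | 30 min |

| run | time / min | electrophile / % | product / % |
|---|---|---|---|
| gamma | 5.00 | 31.3 | 1.4 |
| gamma | 10.0 | 59.2 | 5.9 |
| gamma | 15.0 | 85.3 | 17.0 |
| gamma | 20.0 | 76.9 | 22.7 |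
| gamma | 25.0 | 72.1 | 28.1 |
| gamma | 30.0 | 67.9 | 34.3 |
| epsilon | 2.50 | 15.9 | 0.3 |
| epsilon | 4.00 | 24.7 | 1.0 |
| epsilon | 6.00 | 36.4 | 5.3 |
| epsilon | 10.0 | 59.8 | 7.8 |
| epsilon | 20.0 | 77.7 | 23.4 |
| epsilon | 30.0 | 68.3 | 33.0 |

(each reading ± 1 percentage point)

- percentages count the whole charge, also what has not yet gone in

- part of the electrophile that has reacted at the end, ochre
- part of the electrophile that has reacted at the end, grey
- what raising the equivalents of free base from its lowest to its highest value here does to the part of the electrophile that has reacted (changes below 5 percentage points count as none) (no change / it falls / it rises)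

I read the two tables row against row. At 20.0 min gamma held 76.9 % of electrophile and epsilon 77.7 %; at 30.0 min they held 67.9 % and 68.3 %. Each gap was smaller than the scatter of 1 percentage point, although free base differed, 0.58 equiv against 0.71 equiv.

So I worked with the fraction left. Let f be the electrophile left as a fraction of its charge, and g its reciprocal. If electrophile and nucleophile go one for one from equal charges, at a rate proportional to both, g climbs in a straight line once the feed is over. Over those 10.0 min, g climbed 0.172 in gamma and 0.177 in epsilon. Pooled, that gives 0.0175 min⁻¹, which I call κ, the clearing rate: the climb of g per minute after the feed, in the field's terms an apparent second-order rate constant times the charge.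

My own figure for ochre and grey was the mean of the two runs, 31.9 % reacted, with the same charges of electrophile and nucleophile, the same feed and the same clock; only free base differed. The forecast stood 1.1 points higher, at 33 % for ochre and 33 % for grey, with no change as the trend: “The rate therefore shows no dependence on base over this range”.

Ochre reached 32.7 % and grey 32.9 %, so the trend was no change: the change from the lowest to the highest value was 0.18 points, and the difference in free base was no reason for the level.

    electrophile + nucleophile → acid set free + product (k = 1.40 L mol⁻¹ min⁻¹)
    acid set free + free base ⇌ salt of the base (K = 1.60 × 10⁶ L mol⁻¹, k = 40.0 L mol⁻¹ min⁻¹)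
    nucleophile + acid set free ⇌ protonated nucleophile, settled at all times (K = 3100 L mol⁻¹)

Ochre's level came from the time allowed together with the joining of nucleophile and acid set free: without that joining it reached 38.4 %, and left until 300 min it reached 82.9 %. From ochre's 67.3 % at 30 min, κ leaves 16.1 % at 300 min, and the flask held 17.1 %. For a neighbour flask like ochre but charged with 8.0 mM of electrophile, I scaled κ with the charge to 0.00699 min⁻¹ and g's climb above unity likewise, which leaves 83.7 %; that neighbour kept 82 %.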